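Everything rests on cutting the bond between the bridge methine and C7' of the dihydroisocoumarin ring (isochroman numbering; primes mark the lactone half). The bridge carbon sits on C7 of the other bicycle, between O6 and O8, so it is an ortho-hydroxybenzylic carbon. C7' is the only unsubstituted carbon of the lactone arene and lies between two phenolic OH groups. A chiral phosphoric acid dehydrates an epimeric 7-(1-hydroxyethyl)isochroman-6,8-diol to a planar ortho-quinone methide and delivers C7' of the unprotected lactone to one face. This gives fragment union, C–C bond and bridge stereocentre in one stereoconvergent operation. Both partners stem from one isochroman. The left ring is carried one oxidation level low and dehydrogenated last.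

Key step: step 10

Assumption: the sense of induction cannot be derived for this substrate pair, so TRIP is defined as whichever of its two commercial enantiomers is shown by a first run to lead to the bridge configuration of 15.

Step 1
Reactants: 1 2-bromo-4,6-dimethoxybenzaldehyde
Product: 2 1-bromo-3,5-dimethoxy-2-methylbenzene
Conditions: Et3SiH (3 equiv), TFA, CH2Cl2, 0 °C → rt
Reagents that add atoms: none
Why: Ionic hydrogenation (silane/Brønsted acid): the aldehyde carbon is ortho and para to methoxy groups, so the protonated aldehyde and then the benzylic cation each accept hydride from the silane, while the aryl bromide and the ethers are inert.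

Step 2
Reactants: 2 1-bromo-3,5-dimethoxy-2-methylbenzene; 3 (2S,3S)-2,3-dimethyloxirane
Product: 5 (2S,3S)-3-(3,5-dimethoxy-2-methylphenyl)butan-2-ol, via aryl Grignard reagent 4 (not isolated)
Conditions: Mg, THF, reflux; CuI (10 mol %), 3, −30 → 0 °C; H2O
Reagents that add atoms: none
Why: Copper-catalysed SN2 opening of an epoxide by an aryl Grignard reagent: the two carbons of the C2-symmetric trans-epoxide are equivalent, attack occurs with inversion, and this sets the benzylic centre (future C4 and C4', S) while the carbinol keeps its S configuration.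

Step 3
Reactants: 5 (2S,3S)-3-(3,5-dimethoxy-2-methylphenyl)butan-2-ol
Product: 6 (2R,3S)-3-(3,5-dimethoxy-2-methylphenyl)butan-2-yl 4-nitrobenzoate
Conditions: 4-O2NC6H4CO2H, PPh3, DIAD, toluene, 0 °C → rt
Reagents that add atoms: 4-nitrobenzoic acid, O=C(O)c1ccc(cc1)[N+](=O)[O-]
Why: Mitsunobu inversion with 4-nitrobenzoic acid (the acid of choice for hindered secondary alcohols): SN2 displacement of the oxyphosphonium group turns the S carbinol into the R ester (future C3 and C3'), and aryl participation is not favoured because both methoxy groups are meta to the side chain.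

Step 4
Reactants: 6 (2R,3S)-3-(3,5-dimethoxy-2-methylphenyl)butan-2-yl 4-nitrobenzoate
Product: 7 (2R,3S)-3-(3,5-dimethoxy-2-methylphenyl)butan-2-ol
Conditions: K2CO3 (cat.), MeOH, rt
Reagents that add atoms: none
Why: Base-catalysed transesterification breaks only the acyl–oxygen bond, so the R carbinol centre is released unchanged.

Step 5
Reactants: 7 (2R,3S)-3-(3,5-dimethoxy-2-methylphenyl)butan-2-ol
Product: 8 (3R,4S)-6,8-dimethoxy-3,4,5-trimethylisochroman
Conditions: CH2(OMe)2 (1.5 equiv), TMSOTf (cat.), CH2Cl2, 0 °C → rt
Reagents that add atoms: dimethoxymethane, COCOC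
Why: Oxa-Pictet–Spengler cyclisation: the alcohol and the formaldehyde acetal give an oxocarbenium ion that closes the pyran ring on the only free position ortho to the side chain, which is para to one methoxy group and ortho to the other, and no stereocentre is touched.

Step 6
Reactants: 8 (3R,4S)-6,8-dimethoxy-3,4,5-trimethylisochroman
Product: 9 (3R,4S)-6,8-dimethoxy-3,4,5-trimethylisochroman-1-one
Conditions: CrO3, aq. H2SO4, acetone, 0 °C
Reagents that add atoms: chromium trioxide, O=[Cr](=O)=O
Why: Jones oxidation of a benzylic ether: C1–H is benzylic, alpha to oxygen and activated by the ortho and para methoxy groups, so it is oxidised through the lactol to the isochroman-1-one ahead of the tertiary C4–H and the aryl methyl group.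

Step 7
Reactants: 9 (3R,4S)-6,8-dimethoxy-3,4,5-trimethylisochroman-1-one
Product: 10 (3R,4S)-6,8-dihydroxy-3,4,5-trimethylisochroman-1-one
Conditions: BBr3 (3 equiv), CH2Cl2, −78 °C → rt; H2O
Reagents that add atoms: none
Why: Lewis-acid cleavage of aryl methyl ethers with boron tribromide, helped at O8 by chelation to the lactone carbonyl, while the secondary lactone C–O bond and both stereocentres are not affected at or below room temperature.

Step 8
Reactants: 8 (3R,4S)-6,8-dimethoxy-3,4,5-trimethylisochroman
Product: 11 (3R,4S)-3,4,5-trimethylisochroman-6,8-diol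
Conditions: BBr3 (2.5 equiv), CH2Cl2, −78 → 0 °C; H2O
Reagents that add atoms: none
Why: Boron tribromide cleavage of aryl methyl ethers; should the benzylic C1–O2 bond open as well, the resulting hydroxybenzyl bromide recloses onto the pendant secondary oxygen on work-up without the C3–O bond ever being broken, so both stereocentres persist.

Step 9
Reactants: 11 (3R,4S)-3,4,5-trimethylisochroman-6,8-diol
Product: 13 (3R,4S)-7-(1-hydroxyethyl)-3,4,5-trimethylisochroman-6,8-diol (both carbinol epimers), via bis(bromomagnesium) phenolate 12 (not isolated)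
Conditions: EtMgBr (2.1 equiv), Et2O → CH2Cl2, 0 °C; CH3CHO (1.2 equiv), 0 °C → rt; H2O (pH 7); used without chromatography
Reagents that add atoms: acetaldehyde, CC=O
Why: Casiraghi-type ortho-hydroxyalkylation of a magnesium phenolate: the aldehyde is bound to the phenolate magnesium and attacked through a six-membered chelate by the ortho carbon, C7 is the only free ring position, the product stays masked as a magnesium chelate below room temperature, and the new carbinol centre needs no control because it is erased in step 10.

Step 10
Reactants: 13 (3R,4S)-7-(1-hydroxyethyl)-3,4,5-trimethylisochroman-6,8-diol; 10 (3R,4S)-6,8-dihydroxy-3,4,5-trimethylisochroman-1-one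
Product: 15 (3R,4S)-7-{(1S)-1-[(3R,4S)-6,8-dihydroxy-3,4,5-trimethylisochroman-7-yl]ethyl}-6,8-dihydroxy-3,4,5-trimethylisochroman-1-one, via ortho-quinone methide 14 (not isolated)
Conditions: TRIP (10 mol %, enantiomer chosen for the bridge configuration of 15), 10 (1.5 equiv), 4 Å MS, CH2Cl2–toluene, −40 → −10 °C, slow addition of 13
Reagents that add atoms: none
Why: The acid protonates the benzylic hydroxyl of either epimer of 13 and, with push from O6–H or O8–H, expels water to give the planar ortho-quinone methide 14, so the carbinol mixture converges; C7' of 10 then adds to the exocyclic methide carbon and proton loss rearomatises both rings. The closest known reaction type is the chiral-phosphoric-acid-catalysed Friedel–Crafts alkylation of phenols and naphthols with ortho-quinone methides generated in situ from ortho-hydroxybenzyl alcohols. No ring is closed. The bridge stereocentre is controlled by the catalyst, which binds the carbonyl oxygen of 14 through P–OH and O6'–H of 10 through P=O and leaves one methide face open between its 3,3'-aryl groups; the two tautomers of 14 (C6=O or C8=O) are related by a half turn about the C7–methide axis and so lead to the same bridge configuration, and the ring stereocentres are too remote to interfere. Chemoselectivity is secured by the substitution pattern: every ring carbon of 13 is substituted (C5 methyl, C8a in the pyran ring), so it cannot alkylate itself, and 10 offers only C7'. O-alkylation of 10 and tautomerisation of 14 to the 7-vinyl resorcinol are reversible under the acid whereas C–C bond formation is not, and slow addition of 13 keeps 14 dilute.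

Step 11
Reactants: 15 coupled isochroman–isochromanone
Product: 16 dicitrinone H, (3R,4S)-7-{(1R)-1-[(3R,4S)-6-hydroxy-3,4,5-trimethyl-8-oxo-4,8-dihydro-3H-isochromen-7-yl]ethyl}-6,8-dihydroxy-3,4,5-trimethylisochroman-1-one (the bridge is spatially unchanged; its descriptor changes from S to R because the CIP ranking of the two rings is reversed)
Conditions: DDQ (1.05 equiv), 1,4-dioxane, rt
Reagents that add atoms: none
Why: DDQ dehydrogenation by hydride abstraction (the reaction type used for C1–H functionalisation of isochromans): C1–H is alpha to O2 and ortho/para to the two phenols of the more electron-rich ring, the resulting 6,8-dihydroxyisochromenylium ion loses the O8 proton to give the quinone methide, and the bridge C–H is shielded by four ortho oxygens and cannot align with either arene.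

Compound list
1 | 2-bromo-4,6-dimethoxybenzaldehyde | O=Cc1c(Br)cc(OC)cc1OC | starting material
2 | 1-bromo-3,5-dimethoxy-2-methylbenzene | Cc1c(Br)cc(OC)cc1OC | intermediate
3 | (2S,3S)-2,3-dimethyloxirane | C[C@@H]1O[C@H]1C | starting material
4 | (3,5-dimethoxy-2-methylphenyl)magnesium bromide | COc1cc(OC)c(C)c([Mg]Br)c1 | intermediate
5 | (2S,3S)-3-(3,5-dimethoxy-2-methylphenyl)butan-2-ol | C[C@H](O)[C@@H](C)c1cc(OC)cc(OC)c1C | intermediate
6 | (2R,3S)-3-(3,5-dimethoxy-2-methylphenyl)butan-2-yl 4-nitrobenzoate | C[C@@H](OC(=O)c1ccc(cc1)[N+](=O)[O-])[C@@H](C)c1cc(OC)cc(OC)c1C | intermediate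
7 | (2R,3S)-3-(3,5-dimethoxy-2-methylphenyl)butan-2-ol | C[C@@H](O)[C@@H](C)c1cc(OC)cc(OC)c1C | intermediate
8 | (3R,4S)-6,8-dimethoxy-3,4,5-trimethylisochroman | Cc1c(OC)cc(OC)c2CO[C@H](C)[C@@H](C)c12 | intermediate
9 | (3R,4S)-6,8-dimethoxy-3,4,5-trimethylisochroman-1-one | Cc1c(OC)cc(OC)c2C(=O)O[C@H](C)[C@@H](C)c12 | intermediate
10 | (3R,4S)-6,8-dihydroxy-3,4,5-trimethylisochroman-1-one | Cc1c(O)cc(O)c2C(=O)O[C@H](C)[C@@H](C)c12 | intermediate
11 | (3R,4S)-3,4,5-trimethylisochroman-6,8-diol | Cc1c(O)cc(O)c2CO[C@H](C)[C@@H](C)c12 | intermediate
12 | bis(bromomagnesium) salt of 11 | Cc1c(O[Mg]Br)cc(O[Mg]Br)c2CO[C@H](C)[C@@H](C)c12 | intermediate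
13 | (3R,4S)-7-(1-hydroxyethyl)-3,4,5-trimethylisochroman-6,8-diol, carbinol centre undefined | Cc1c(O)c(C(C)O)c(O)c2CO[C@H](C)[C@@H](C)c12 | intermediate
14 | (3R,4S)-7-ethylidene-6-hydroxy-3,4,5-trimethyl-3,4-dihydro-1H-isochromen-8(7H)-one, alkene geometry mobile | CC1=C(O)C(=CC)C(=O)C2=C1[C@H](C)[C@@H](C)OC2 | intermediate
15 | (3R,4S)-7-{(1S)-1-[(3R,4S)-6,8-dihydroxy-3,4,5-trimethylisochroman-7-yl]ethyl}-6,8-dihydroxy-3,4,5-trimethylisochroman-1-one | Cc1c2c(CO[C@H](C)[C@H]2C)c(O)c([C@H](C)c2c(O)c(C)c3c(c2O)C(=O)O[C@H](C)[C@H]3C)c1O | intermediate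
16 | dicitrinone H | CC1=C2C(=CO[C@H](C)[C@H]2C)C(=O)C([C@H](C)c2c(O)c(C)c3c(c2O)C(=O)O[C@H](C)[C@H]3C)=C1O | target

Total step count: 11. Longest linear sequence: 9 steps (1–5, 8–11).

Steps most likely to fail

Step 10. Facial selectivity may be low, because either flanking oxygen of the methide can dock to the catalyst and an uncatalysed background ionisation competes. The methide may also be lost by cycloaddition to its own vinyl tautomer. The fallback sets out from 8 and 9 and comes back at 15. The bond is made without stereochemistry as an sp2–sp2 bond, and the stereocentre is set afterwards by hydride delivery. Lithiation of 8 at C7 (n-BuLi, THF) and acylation with N-methoxy-N-methylacetamide should give the 7-acetylisochroman F1, which is condensed with tosylhydrazine to the N-tosylhydrazone F2. NBS bromination of 9 at its only free ring position gives the 7-bromolactone F3. Barluenga coupling of F2 and F3 (Pd2(dba)3, XPhos, LiOt-Bu, dioxane, heat) gives the 1,1-diarylethene tetramethyl ether F4, and BBr3 frees the 1,1-diarylethene tetraphenol F5. Asymmetric transfer hydrogenation of this ortho-hydroxy-1,1-diarylethene with a Hantzsch ester and a chiral phosphoric acid gives 15. It runs through a methide whose two substituents (methyl and aryl) differ greatly in size.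

Step 11. Hydride abstraction at the doubly benzylic bridge C–H, or further oxidation of the resorcinol ring, may compete with C1–H abstraction. The fallback sets out from 7, uses 10 and comes back at 16. C1 is not carried through the coupling but is introduced last at the aldehyde level, so no oxidation is needed. BBr3 converts 7 into the side-chain triol F6. Magnesium-phenolate hydroxyalkylation with acetaldehyde between the two phenols gives the benzylic alcohol F7. The phosphoric-acid-catalysed coupling with an excess of 10, using the appropriate enantiomer of the catalyst, gives the seco compound F8, with the bridge configured as in 15. Triethyl orthoformate and trifluoroacetic acid then formylate the last free ring position through the mixed orthoester of the side-chain alcohol, and the hydroxy aldehyde closes and loses water to 16.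

Step 9. The magnesium-bound carbinol may ionise and the methide be captured by a second phenolate (symmetrical dimer formation), and acetaldehyde may undergo aldol self-condensation. The fallback sets out from 11 and comes back at 13, and the two carbons are introduced one at a time. Casnati–Skattebøl ortho-formylation (MgCl2, Et3N, paraformaldehyde, MeCN, reflux) gives the 7-carbaldehyde F9, a hydrogen-bonded 2,6-dihydroxybenzaldehyde that cannot ionise. Excess MeMgBr (THF, −78 → 0 °C) then adds to it to give 13.

Further compounds
F1 | step 10 | 1-[(3R,4S)-6,8-dimethoxy-3,4,5-trimethylisochroman-7-yl]ethanone | Cc1c(OC)c(C(C)=O)c(OC)c2CO[C@H](C)[C@@H](C)c12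
F2 | step 10 | N-tosylhydrazone of F1 | Cc1c(OC)c(C(C)=NNS(=O)(=O)c3ccc(C)cc3)c(OC)c2CO[C@H](C)[C@@H](C)c12
F3 | step 10 | (3R,4S)-7-bromo-6,8-dimethoxy-3,4,5-trimethylisochroman-1-one | Cc1c(OC)c(Br)c(OC)c2C(=O)O[C@H](C)[C@@H](C)c12
F4 | step 10 | (3R,4S)-7-{1-[(3R,4S)-6,8-dimethoxy-3,4,5-trimethylisochroman-7-yl]ethenyl}-6,8-dimethoxy-3,4,5-trimethylisochroman-1-one | Cc1c2c(CO[C@H](C)[C@H]2C)c(OC)c(C(=C)c2c(OC)c(C)c3c(c2OC)C(=O)O[C@H](C)[C@H]3C)c1OC
F5 | step 10 | (3R,4S)-7-{1-[(3R,4S)-6,8-dihydroxy-3,4,5-trimethylisochroman-7-yl]ethenyl}-6,8-dihydroxy-3,4,5-trimethylisochroman-1-one | Cc1c2c(CO[C@H](C)[C@H]2C)c(O)c(C(=C)c2c(O)c(C)c3c(c2O)C(=O)O[C@H](C)[C@H]3C)c1O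
F6 | step 11 | 5-[(2S,3R)-3-hydroxybutan-2-yl]-4-methylbenzene-1,3-diol | C[C@@H](O)[C@@H](C)c1cc(O)cc(O)c1C
F7 | step 11 | 2-(1-hydroxyethyl)-5-[(2S,3R)-3-hydroxybutan-2-yl]-4-methylbenzene-1,3-diol, benzylic carbinol undefined | C[C@@H](O)[C@@H](C)c1cc(O)c(C(C)O)c(O)c1C
F8 | step 11 | (3R,4S)-7-{1-[2,6-dihydroxy-4-((2S,3R)-3-hydroxybutan-2-yl)-3-methylphenyl]ethyl}-6,8-dihydroxy-3,4,5-trimethylisochroman-1-one, bridge as in 15 | C[C@@H](O)[C@@H](C)c1cc(O)c([C@H](C)c2c(O)c(C)c3c(c2O)C(=O)O[C@H](C)[C@H]3C)c(O)c1C
F9 | step 9 | (3R,4S)-6,8-dihydroxy-3,4,5-trimethylisochroman-7-carbaldehyde | Cc1c(O)c(C=O)c(O)c2CO[C@H](C)[C@@H](C)c12
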